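**Plan**
1. Retrosynthesis: the cyclohexadienone ring is cut at C1–C2 (C1 is the ketone carbon next to the gem-diprenyl carbon C6, C2 is the ring carbon that carries the isoindolinone). Then the lactam N–C(=O) bond is cut, then the bond from C3 of the isoindolinone to its CH2 (Mannich), then the enone (Meyer–Schuster, back to a methyl ketone and propyne), then the two prenyl–C6 bonds.
2. Enabling feature: the carbocycle is an enolised cyclic β-diketone. C2 is the α-carbon of the C3 carbonyl and lies 1,5 to the acyl carbon C1 on quaternary C6, and C2 is also β to the lactam nitrogen. An open-chain β-amino ketone diester with C6 already fully substituted can therefore close both rings by N- and then C-acylation.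
3. Forward order: acetoacetate is diprenylated and homologated to an (E)-enone ester (chain); the chain is joined to a 2-carbomethoxyaryl sulfinimine; in the last step the lactam closes first and the carbocycle second.
4. Stereochemistry: the single stereocentre comes from (R)-tert-butanesulfinamide in the Mannich addition. It is held through the final base step because the lactam nitrogen is metalated before the ketone enolate forms.
5. No dearomatisation or late prenylation is needed: the quaternary carbon is made by enolate alkylation before any ring exists.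

Key step: step 9

Remark: 17 is an enolised cyclic β-diketone and is obtained as its tautomeric system, drawn as in the target; enone 12 and its descendants are drawn as the (E)-isomers, a geometry that step 9 erases.

**Step 1**
Reactants: 1 methyl 3-methoxy-2-methylbenzoate
Product: 2 methyl 2-(bromomethyl)-3-methoxybenzoate
Conditions: NBS (1.05 equiv), AIBN (cat.), PhCF3, 85 °C
Reagents that add atoms: N-bromosuccinimide, O=C1CCC(=O)N1Br
Why: Wohl–Ziegler radical bromination at the only benzylic C–H position, kept at the monobromide by the stoichiometry.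

**Step 2**
Reactants: 2 methyl 2-(bromomethyl)-3-methoxybenzoate
Product: 3 methyl 2-formyl-3-methoxybenzoate
Conditions: N-methylmorpholine N-oxide (4 equiv), 4 Å MS, MeCN, rt
Reagents that add atoms: N-methylmorpholine N-oxide, C[N+]1([O-])CCOCC1
Why: Kornblum-type oxidation with an amine N-oxide: SN2 displacement of bromide by the N-oxide oxygen and loss of N-methylmorpholine should give the aldehyde without over-oxidation and at a temperature where lactonisation to the phthalide is slow.

**Step 3**
Reactants: 3 methyl 2-formyl-3-methoxybenzoate; 4 (R)-2-methylpropane-2-sulfinamide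
Product: 5 methyl 2-[(E)-{[(R)-tert-butylsulfinyl]imino}methyl]-3-methoxybenzoate
Conditions: Ti(OEt)4 (2 equiv), THF, rt
Reagents that add atoms: none
Why: Lewis-acid-mediated condensation of an aldehyde with tert-butanesulfinamide, Ti(OEt)4 also scavenging water, should give the (E)-sulfinyl aldimine with the sulfur configuration untouched.

**Step 4**
Reactants: 6 methyl 3-oxobutanoate; 7 1-bromo-3-methylbut-2-ene (2.3 equiv)
Product: 9 methyl 2-acetyl-5-methyl-2-(3-methylbut-2-en-1-yl)hex-4-enoate, via monoprenyl keto ester 8 (not isolated)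
Conditions: NaH (2.2 equiv, two portions), THF then THF–DMF, 0 °C → rt
Reagents that add atoms: none
Why: Twofold acetoacetic ester C-alkylation (SN2 at the primary allylic carbon of a soft electrophile) builds the gem-diprenyl quaternary carbon before any ring exists.

**Step 5**
Reactants: 9 methyl 2-acetyl-5-methyl-2-(3-methylbut-2-en-1-yl)hex-4-enoate; 10 prop-1-yn-1-ylmagnesium bromide
Product: 11 methyl 3-hydroxy-3-methyl-2,2-bis(3-methylbut-2-en-1-yl)hex-4-ynoate (racemic)
Conditions: MeC≡CMgBr (1.5 equiv), THF, −40 → 0 °C; aq. NH4Cl
Reagents that add atoms: none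
Why: 1,2-addition of a slim, weakly basic alkynyl Grignard reagent to the methyl ketone, the neopentyl ester being too hindered to compete; the new carbinol centre is racemic and is destroyed in step 6.

**Step 6**
Reactants: 11 methyl 3-hydroxy-3-methyl-2,2-bis(3-methylbut-2-en-1-yl)hex-4-ynoate
Product: 12 methyl (3E)-3-methyl-2,2-bis(3-methylbut-2-en-1-yl)-5-oxohex-3-enoate
Conditions: VO(OSiPh3)3 (5 mol %), toluene, 110 °C
Reagents that add atoms: none
Why: Meyer–Schuster rearrangement: the vanadate ester of the tertiary propargylic alcohol undergoes a 1,3-oxygen shift to an allenyl vanadate that tautomerises to the enone, under neutral conditions that spare the prenyl groups, with the acetyl group expected trans to the quaternary carbon.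

**Step 7**
Reactants: 12 methyl (3E)-3-methyl-2,2-bis(3-methylbut-2-en-1-yl)-5-oxohex-3-enoate (1.2 equiv); 5 methyl 2-[(E)-{[(R)-tert-butylsulfinyl]imino}methyl]-3-methoxybenzoate
Product: 14 methyl 2-[(1S,4E)-1-{[(R)-tert-butylsulfinyl]amino}-6-(methoxycarbonyl)-5,9-dimethyl-6-(3-methylbut-2-en-1-yl)-3-oxodeca-4,8-dien-1-yl]-3-methoxybenzoate, via lithium enolate 13 (not isolated)
Conditions: LiN(iPr)2 (1.15 equiv), THF, −78 °C; then 5, −78 °C; AcOH, −78 °C
Reagents that add atoms: none
Why: Mannich addition of a kinetic lithium enolate to an N-tert-butanesulfinyl aldimine: cold deprotonation takes the acetyl CH3, and the cross-conjugated enolate should add through a closed six-membered chair transition state (lithium bridging enolate and sulfinyl oxygens, tert-butyl equatorial) to the Si face of the (R)-sulfinyl imine, setting the (S)-configured carbon (the same spatial arrangement is named R in 17 through a change of CIP priorities); the (E)-enone keeps the aliphatic ester out of reach of the enolate, and the cold acidic quench stops the sulfinamide anion from closing onto the aryl ester.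

**Step 8**
Reactants: 14 methyl 2-[(1S,4E)-1-{[(R)-tert-butylsulfinyl]amino}-6-(methoxycarbonyl)-5,9-dimethyl-6-(3-methylbut-2-en-1-yl)-3-oxodeca-4,8-dien-1-yl]-3-methoxybenzoate
Product: 15 methyl 2-[(1S,4E)-1-amino-6-(methoxycarbonyl)-5,9-dimethyl-6-(3-methylbut-2-en-1-yl)-3-oxodeca-4,8-dien-1-yl]-3-methoxybenzoate hydrochloride
Conditions: HCl (4 M in dioxane, 2 equiv), MeOH, 0 °C; evaporate, triturate with Et2O
Reagents that add atoms: hydrogen chloride, Cl
Why: Acidic methanolysis of the S–N bond removes the auxiliary as its methyl sulfinate, and keeping the amine protonated prevents both lactam closure and β-elimination until step 9; short exposure at 0 °C should spare the prenyl groups.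

**Step 9**
Reactants: 15 methyl 2-[(1S,4E)-1-amino-6-(methoxycarbonyl)-5,9-dimethyl-6-(3-methylbut-2-en-1-yl)-3-oxodeca-4,8-dien-1-yl]-3-methoxybenzoate hydrochloride
Product: 17 (3R)-3-[2-hydroxy-4-methyl-5,5-bis(3-methylbut-2-en-1-yl)-6-oxocyclohexa-1,3-dien-1-yl]-4-methoxy-2,3-dihydro-1H-isoindol-1-one, via lactam 16 (not isolated)
Conditions: KOtBu (5 equiv), THF, 0 °C → rt; AcOH, 0 °C; work-up at pH 4
Reagents that add atoms: none
Why: Mechanism: KOtBu frees the amine, which attacks the ortho methyl ester to give lactam 16, and the new N–H, now the most acidic site, is deprotonated at once so that the β-amido group can no longer leave by E1cB; the excess base then equilibrates the ketone enolates, the cross-conjugated dienolate formed at the vinylic methyl erases the enone geometry (E, Z and β,γ-isomers interconvert), and the enolate of the CH2 next to the isoindolinone attacks the neopentyl methyl ester in a cisoid form to make the C1–C2 bond, loss of methoxide and deprotonation of the resulting β-diketone making the closure irreversible. The closest known reaction types are the lactamisation of 2-(aminoalkyl)benzoates and the intramolecular Claisen (Dieckmann-type) condensation of δ-keto esters to cyclic 1,3-diones, as in the dimedone synthesis and the alkoxide-induced rearrangement of enol lactones to 1,3-diones. Ring closures: the lactam forms by 5-exo-trig acyl substitution and the carbocycle by 6-(enolendo)-exo-trig acyl substitution. No stereocentre is formed; the existing one is retained because nitrogen is anionic throughout the C-acylation and its C–H is not acidic. Selectivity needed: C- over O-acylation (an O-acylated enol lactone is reopened by alkoxide, so the C-acylated enolate is the thermodynamic sink), attack by the α′-carbon and not by the α- or γ-carbon (these would give four-membered rings), and no attack on the lactam carbonyl (an amidate), all secured by ring size and by the acidity of the product.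

**Compound list**
1 | methyl 3-methoxy-2-methylbenzoate | COC(=O)c1cccc(OC)c1C | starting material
2 | methyl 2-(bromomethyl)-3-methoxybenzoate | COC(=O)c1cccc(OC)c1CBr | intermediate
3 | methyl 2-formyl-3-methoxybenzoate | COC(=O)c1cccc(OC)c1C=O | intermediate
4 | (R)-2-methylpropane-2-sulfinamide | CC(C)(C)[S@@](=O)N | starting material
5 | methyl 2-[(E)-{[(R)-tert-butylsulfinyl]imino}methyl]-3-methoxybenzoate | COC(=O)c1cccc(OC)c1/C=N/[S@](=O)C(C)(C)C | intermediate
6 | methyl 3-oxobutanoate | CC(=O)CC(=O)OC | starting material
7 | 1-bromo-3-methylbut-2-ene | CC(C)=CCBr | starting material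
8 | methyl 2-acetyl-5-methylhex-4-enoate (racemic, not isolated) | CC(=O)C(CC=C(C)C)C(=O)OC | intermediate
9 | methyl 2-acetyl-5-methyl-2-(3-methylbut-2-en-1-yl)hex-4-enoate | CC(=O)C(CC=C(C)C)(CC=C(C)C)C(=O)OC | intermediate
10 | prop-1-yn-1-ylmagnesium bromide | CC#C[Mg]Br | starting material
11 | methyl 3-hydroxy-3-methyl-2,2-bis(3-methylbut-2-en-1-yl)hex-4-ynoate (racemic) | CC#CC(C)(O)C(CC=C(C)C)(CC=C(C)C)C(=O)OC | intermediate
12 | methyl (3E)-3-methyl-2,2-bis(3-methylbut-2-en-1-yl)-5-oxohex-3-enoate | CC(=O)/C=C(\C)C(CC=C(C)C)(CC=C(C)C)C(=O)OC | intermediate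
13 | lithium (3E)-6-methoxy-4-methyl-5,5-bis(3-methylbut-2-en-1-yl)-6-oxohexa-1,3-dien-2-olate (enolate of 12, not isolated) | [Li]OC(=C)/C=C(\C)C(CC=C(C)C)(CC=C(C)C)C(=O)OC | intermediate
14 | methyl 2-[(1S,4E)-1-{[(R)-tert-butylsulfinyl]amino}-6-(methoxycarbonyl)-5,9-dimethyl-6-(3-methylbut-2-en-1-yl)-3-oxodeca-4,8-dien-1-yl]-3-methoxybenzoate | COC(=O)c1cccc(OC)c1[C@H](CC(=O)/C=C(\C)C(CC=C(C)C)(CC=C(C)C)C(=O)OC)N[S@](=O)C(C)(C)C | intermediate
15 | methyl 2-[(1S,4E)-1-amino-6-(methoxycarbonyl)-5,9-dimethyl-6-(3-methylbut-2-en-1-yl)-3-oxodeca-4,8-dien-1-yl]-3-methoxybenzoate hydrochloride | COC(=O)c1cccc(OC)c1[C@H](CC(=O)/C=C(\C)C(CC=C(C)C)(CC=C(C)C)C(=O)OC)N.Cl | intermediate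
16 | methyl (3E)-6-[(1S)-7-methoxy-3-oxo-2,3-dihydro-1H-isoindol-1-yl]-3-methyl-2,2-bis(3-methylbut-2-en-1-yl)-5-oxohex-3-enoate (not isolated) | COc1cccc2c1[C@H](CC(=O)/C=C(\C)C(CC=C(C)C)(CC=C(C)C)C(=O)OC)NC2=O | intermediate
17 | (3R)-3-[2-hydroxy-4-methyl-5,5-bis(3-methylbut-2-en-1-yl)-6-oxocyclohexa-1,3-dien-1-yl]-4-methoxy-2,3-dihydro-1H-isoindol-1-one | COc1cccc2c1[C@H](C1=C(O)C=C(C)C(CC=C(C)C)(CC=C(C)C)C1=O)NC2=O | target

**Totals**
Total step count: 9.
Longest linear sequence: 6 steps (steps 1, 2, 3, 7, 8, 9 from 1; equally steps 4, 5, 6, 7, 8, 9 from 6).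

**Steps most likely to fail**

Step 9. What may go wrong: the (E)-enone may reach a cyclisable geometry too slowly and the neopentyl ester may be attacked too slowly, so that base-induced decomposition competes. Configuration may also be partly lost through reversible β-elimination of the amide nitrogen in any enolate that is still protonated on nitrogen. Fallback (sets out from 12 and 3, comes back at 17): the carbocycle is closed before the stereocentre exists. Enone ester 12 with NaOMe in MeOH at reflux should give 3-hydroxy-5-methyl-6,6-bis(3-methylbut-2-en-1-yl)cyclohexa-2,4-dien-1-one F1. Aldehyde 3 with NH3 in MeOH should give racemic 3-hydroxy-4-methoxy-2,3-dihydro-1H-isoindol-1-one F2. F1 and F2 are then joined by enantioselective amidoalkylation under a BINOL-derived chiral phosphoric acid (3,3′-bis(2,4,6-triisopropylphenyl) type, enantiomer chosen for the (R) product) in toluene with 4 Å MS. The acid generates the N-acylimine from F2 and directs C2 of F1 to one of its faces, giving 17.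

Step 7. What may go wrong: facial selectivity may be poor, because lithium can be chelated by the ortho ester and methoxy groups in place of the sulfinyl oxygen; the sulfinamide anion may also close early onto the aryl ester and then suffer β-elimination. Fallback (sets out from 5 and 9, comes back at 16): the stereocentre is set with a small, non-enolisable nucleophile and the ketone is unveiled afterwards. Zinc-mediated propargylation of 5 (propargyl bromide, Zn, THF, solvent system chosen for the (S)-configured carbon) should give methyl 2-[(1S)-1-{[(R)-tert-butylsulfinyl]amino}but-3-yn-1-yl]-3-methoxybenzoate F3. HCl in MeOH gives the amine hydrochloride F4, which Et3N in MeOH closes to (3S)-4-methoxy-3-(prop-2-yn-1-yl)-2,3-dihydro-1H-isoindol-1-one F5. Double deprotonation (n-BuLi, 2 equiv, THF, −78 °C) and addition of the acetylide to ketone 9 gives the propargylic alcohol F6. Meyer–Schuster rearrangement as in step 6 (VO(OSiPh3)3, toluene) then gives lactam 16, which is carried on with KOtBu as in step 9.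

Step 6. What may go wrong: dehydration of the tertiary alcohol to an enyne, or retro-aldol fragmentation, may outrun the 1,3-oxygen shift. Fallback (sets out from 9, comes back at 12): the vinylic methyl is introduced by carbometalation instead. Ketone 9 is converted via its enol phosphate F7 (LiN(iPr)2, ClP(O)(OEt)2, THF, −78 °C) and elimination with further LiN(iPr)2 into methyl 2-ethynyl-5-methyl-2-(3-methylbut-2-en-1-yl)hex-4-enoate F8. Acylation of the alkyne (AcCl, PdCl2(PPh3)2, CuI, Et3N) gives the ynone F9. Me2CuLi (THF, −78 °C) adds methyl to the alkyne carbon next to the quaternary centre and should give 12 after protonation; a (Z)-rich product is equilibrated to the (E)-isomer with catalytic iodine before step 7.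

**Further compounds**
F1 | step 9 | 3-hydroxy-5-methyl-6,6-bis(3-methylbut-2-en-1-yl)cyclohexa-2,4-dien-1-one | O=C1C=C(O)C=C(C)C1(CC=C(C)C)CC=C(C)C
F2 | step 9 | 3-hydroxy-4-methoxy-2,3-dihydro-1H-isoindol-1-one (racemic) | COc1cccc2c1C(O)NC2=O
F3 | step 7 | methyl 2-[(1S)-1-{[(R)-tert-butylsulfinyl]amino}but-3-yn-1-yl]-3-methoxybenzoate | COC(=O)c1cccc(OC)c1[C@H](CC#C)N[S@](=O)C(C)(C)C
F4 | step 7 | methyl 2-[(1S)-1-aminobut-3-yn-1-yl]-3-methoxybenzoate hydrochloride | COC(=O)c1cccc(OC)c1[C@H](CC#C)N.Cl
F5 | step 7 | (3S)-4-methoxy-3-(prop-2-yn-1-yl)-2,3-dihydro-1H-isoindol-1-one | COc1cccc2c1[C@H](CC#C)NC2=O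
F6 | step 7 | methyl 3-hydroxy-6-[(1S)-7-methoxy-3-oxo-2,3-dihydro-1H-isoindol-1-yl]-3-methyl-2,2-bis(3-methylbut-2-en-1-yl)hex-4-ynoate (carbinol epimers) | COc1cccc2c1[C@H](CC#CC(C)(O)C(CC=C(C)C)(CC=C(C)C)C(=O)OC)NC2=O
F7 | step 6 | methyl 2-{1-[(diethoxyphosphoryl)oxy]ethenyl}-5-methyl-2-(3-methylbut-2-en-1-yl)hex-4-enoate | C=C(OP(=O)(OCC)OCC)C(CC=C(C)C)(CC=C(C)C)C(=O)OC
F8 | step 6 | methyl 2-ethynyl-5-methyl-2-(3-methylbut-2-en-1-yl)hex-4-enoate | C#CC(CC=C(C)C)(CC=C(C)C)C(=O)OC
F9 | step 6 | methyl 5-methyl-2-(3-methylbut-2-en-1-yl)-2-(3-oxobut-1-yn-1-yl)hex-4-enoate | CC(=O)C#CC(CC=C(C)C)(CC=C(C)C)C(=O)OC
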